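**Assumption:** the target SMILES has no stereocentre, so jaspaquinol is achiral. The only stereochemical task is to control the two (E)-trisubstituted alkenes.

## Retrosynthetic overview
1. The hydroquinone is unmasked last, from its dimethyl ether via the quinone (CAN, then dithionite).
2. The key disconnection is the cyclohexenyl C(sp2)–CH2 bond, made by B-alkyl Suzuki coupling of 2,6,6-trimethylcyclohexenyl triflate with a homoallylic 9-BBN borane.
3. The borane comes from hydroboration of a terminal 1,3-diene. The diene comes from an (E)-enal, which comes from E-selective SeO2 oxidation of the geranyl terminus.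
4. The aryl–CH2 bond is made by ortho-lithiation of 1,4-dimethoxybenzene and allylation with geranyl bromide, which supplies the other E-alkene.
5. No ring is formed. The arene and the cyclohexene (from 2,2,6-trimethylcyclohexanone) are both purchased.

## Route

**Step 1**
Reactants: 1, 1,4-dimethoxybenzene; 2, geranyl bromide [(E)-1-bromo-3,7-dimethylocta-2,6-diene]
Product: 3, 2-[(2E)-3,7-dimethylocta-2,6-dienyl]-1,4-dimethoxybenzene
Conditions: n-BuLi, TMEDA, THF, 0 °C to rt; CuI (10 mol %), then 2, −78 °C to rt
Reagents that add atoms: geranyl bromide (2), CC(C)=CCC/C(C)=C/CBr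
Why: Directed ortho-metalation gives a single aryllithium because all four aryl C–H are equivalent, and SN2 allylation at the primary allylic carbon keeps the 2E alkene.

**Step 2**
Reactants: 3
Product: 4, (2E,6E)-8-(2,5-dimethoxyphenyl)-2,6-dimethylocta-2,6-dien-1-ol (some enal 5 forms alongside and is carried forward)
Conditions: SeO2 (0.2 equiv), t-BuOOH (3 equiv), salicylic acid (0.1 equiv), CH2Cl2, 0 °C to rt
Reagents that add atoms: SeO2, O=[Se]=O (O donor); t-BuOOH, CC(C)(C)OO (re-oxidant)
Why: Catalytic SeO2/TBHP allylic oxidation (ene, then [2,3]-sigmatropic shift) attacks the less hindered terminal gem-dimethyl alkene and oxidises only its E-methyl, which sets the second E-trisubstituted alkene.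

**Step 3**
Reactants: 4 (plus co-formed 5)
Product: 5, (2E,6E)-8-(2,5-dimethoxyphenyl)-2,6-dimethylocta-2,6-dienal
Conditions: activated MnO2 (15 equiv), CH2Cl2, rt
Reagents that add atoms: none
Why: MnO2 oxidation is selective for the allylic alcohol, converges the step 2 mixture to one enal, and leaves the alkenes, ArCH2 and OMe groups untouched.

**Step 4**
Reactants: 5
Product: 6, 2-[(2E,6E)-3,7-dimethylnona-2,6,8-trienyl]-1,4-dimethoxybenzene
Conditions: MePPh3Br, KHMDS, THF, 0 °C; then 5, −78 °C to rt
Reagents that add atoms: methyltriphenylphosphonium bromide, C[P+](c1ccccc1)(c1ccccc1)c1ccccc1.[Br-]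
Why: Wittig methylenation of the only carbonyl gives the terminal 1,3-diene without disturbing either E-alkene.

**Step 5** (side branch)
Reactants: 7, 2,2,6-trimethylcyclohexanone (racemic)
Product: 8, 2,6,6-trimethylcyclohex-1-en-1-yl trifluoromethanesulfonate
Conditions: LDA, THF, −78 to 0 °C; PhNTf2, −78 °C to rt
Reagents that add atoms: N-phenylbis(trifluoromethanesulfonimide), O=S(=O)(N(c1ccccc1)S(=O)(=O)C(F)(F)F)C(F)(F)F
Why: In this enol triflate formation only C6 carries an α-H, so one enolate and one tetrasubstituted triflate form, and the ketone's stereocentre is erased.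

**Step 6**
Reactants: 6
Product: 9, B-[(3E,7E)-9-(2,5-dimethoxyphenyl)-3,7-dimethylnona-3,7-dienyl]-9-borabicyclo[3.3.1]nonane (kept as its THF solution under Ar and used directly in step 7)
Conditions: 9-BBN (0.5 M in THF, 1.05 equiv), THF, 0 °C to rt, 4 h
Reagents that add atoms: 9-borabicyclo[3.3.1]nonane (9-BBN-H), [H]B1C2CCCC1CCC2
Why: In this anti-Markovnikov hydroboration the bulky 9-BBN adds only to the monosubstituted vinyl terminus of the diene and places boron on the terminal CH2. This is the same selectivity as homogeraniol-type triene hydroboration. The two trisubstituted E-alkenes react far more slowly and keep their geometry.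

**Step 7**
Reactants: 9; 8
Product: 10, jaspaquinol dimethyl ether, 2-[(2E,6E)-3,7-dimethyl-9-(2,6,6-trimethylcyclohex-1-enyl)nona-2,6-dienyl]-1,4-dimethoxybenzene
Conditions: 8 (1.2 equiv), Pd(OAc)2 (5 mol %), SPhos (10 mol %), aq 3 M K3PO4, degassed THF, 60 °C (added to the solution of 9 from step 6)
Reagents that add atoms: none beyond reactants 8 and 9 (the 9-BBN unit and the triflate are both lost)
Why: Base activates the primary alkyl-9-BBN as its borate, so this B-alkyl Suzuki–Miyaura coupling transfers only the primary alkyl group. A bulky, electron-rich ligand drives oxidative addition into the hindered triflate, and no alkene geometry is affected.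

**Step 8**
Reactants: 10
Product: 11, 2-[(2E,6E)-3,7-dimethyl-9-(2,6,6-trimethylcyclohex-1-enyl)nona-2,6-dienyl]-1,4-benzoquinone
Conditions: CAN (2.5 equiv), MeCN/THF/H2O, 0 °C, 20 min
Reagents that add atoms: water, O (the quinone oxygens come from water; 2 MeOH are lost)
Why: In this CAN oxidative demethylation the 1,4-dimethoxyarene is the most easily oxidised site, so a short, cold reaction spares the three alkyl-substituted alkenes.

**Step 9**
Reactants: 11
Product: 12, jaspaquinol, 2-[(2E,6E)-3,7-dimethyl-9-(2,6,6-trimethylcyclohex-1-enyl)nona-2,6-dienyl]benzene-1,4-diol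
Conditions: Na2S2O4 (excess), Et2O/H2O, rt, 15 min, under Ar (can be run on the crude extract from step 8)
Reagents that add atoms: none
Why: Dithionite reduction of the quinone to the hydroquinone is fast, neutral and chemoselective, so no acid-induced chroman formation or alkene migration occurs.

## Compound list
1 | 1,4-dimethoxybenzene | COc1ccc(OC)cc1 | starting material
2 | geranyl bromide | CC(C)=CCC/C(C)=C/CBr | starting material
3 | 2-geranyl-1,4-dimethoxybenzene | COc1ccc(OC)c(C/C=C(\C)CCC=C(C)C)c1 | intermediate
4 | (2E,6E)-8-(2,5-dimethoxyphenyl)-2,6-dimethylocta-2,6-dien-1-ol | COc1ccc(OC)c(C/C=C(\C)CC/C=C(\C)CO)c1 | intermediate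
5 | (2E,6E)-8-(2,5-dimethoxyphenyl)-2,6-dimethylocta-2,6-dienal | COc1ccc(OC)c(C/C=C(\C)CC/C=C(\C)C=O)c1 | intermediate
6 | 2-[(2E,6E)-3,7-dimethylnona-2,6,8-trienyl]-1,4-dimethoxybenzene | COc1ccc(OC)c(C/C=C(\C)CC/C=C(\C)C=C)c1 | intermediate
7 | 2,2,6-trimethylcyclohexanone (racemic) | CC1CCCC(C)(C)C1=O | starting material
8 | 2,6,6-trimethylcyclohex-1-enyl triflate | CC1=C(OS(=O)(=O)C(F)(F)F)C(C)(C)CCC1 | intermediate
9 | B-[(3E,7E)-9-(2,5-dimethoxyphenyl)-3,7-dimethylnona-3,7-dienyl]-9-BBN | COc1ccc(OC)c(C/C=C(\C)CC/C=C(\C)CCB2C3CCCC2CCC3)c1 | intermediate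
10 | jaspaquinol dimethyl ether | CC1=C(CC/C(C)=C/CC/C(C)=C/Cc2cc(OC)ccc2OC)C(C)(C)CCC1 | intermediate
11 | the corresponding 1,4-benzoquinone | CC1=C(CC/C(C)=C/CC/C(C)=C/CC2=CC(=O)C=CC2=O)C(C)(C)CCC1 | intermediate
12 | jaspaquinol | CC1=C(CC/C(C)=C/CC/C(C)=C/Cc2cc(O)ccc2O)C(C)(C)CCC1 | target

## Summary
**Total steps:** 9. Steps 6 and 7 run in the same flask without isolating 9, and steps 8 and 9 can be telescoped.
**Longest linear sequence:** 8 (steps 1–4 and 6–9). Step 5 is a one-step side branch.

**Three steps most likely to fail**
1. **Step 7.** Oxidative addition and coupling at the doubly flanked tetrasubstituted triflate may be slow, which allows protodeboronation of 9 or triflate hydrolysis.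
   - Fallback: move the disconnection one carbon out.
   - Convert 4 to the allylic bromide (CBr4/PPh3).
   - Alkylate lithiated β-cyclogeranyl phenyl sulfone with it. The sulfone comes from β-cyclocitral by NaBH4, PBr3, then PhSO2Na.
   - Remove the sulfone reductively with PdCl2(dppp)/LiEt3BH.
2. **Step 2.** The yield is likely moderate, with competition from the internal alkene and over-oxidation.
   - Fallback: replace C–H oxidation with terminal alkene cleavage and re-olefination.
   - Treat 3 with NBS in aq THF, then K2CO3, to give the 6,7-epoxide.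
   - Cleave with H5IO6 to give (E)-6-(2,5-dimethoxyphenyl)-4-methylhex-4-enal.
   - An E-selective stabilised Wittig reaction with Ph3P=C(CH3)CHO then gives 5.
3. **Step 8.** Ce(IV) may attack the electron-rich tetrasubstituted alkene or cause quinone dimerisation.
   - Fallback: avoid an oxidative end-game.
   - Start from hydroquinone bis-MOM ether in place of 1 and use the same ortho-lithiation/geranylation sequence.
   - Finish with a single mild acidic deprotection (cat. HCl/MeOH, or TMSBr at −30 °C).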